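The runs come from a simulation with constants of no real substance, and the scatter is random.

**Reading time.** You read these flasks at 8.0 min, so count how many half-lives of free monomer fit into that time.

all flasks: initiator 1.4 mM
- theta: free monomer 0.082 M; run made earlier
- beta: free monomer 0.34 M; run made earlier
- violet: free monomer 0.080 M; time 8.0 min
- amber: free monomer 0.20 M; time 8.0 min
- blue: free monomer 0.40 M; time 8.0 min
- grey: free monomer 0.80 M; time 8.0 min
- red: free monomer 1.5 M; time 8.0 min

- theta (time / min: monomer in chains / %): 0.833: 68; 1.50: 82; 2.50: 96; 3.00: 101; 4.00: 100
- beta (time / min: monomer in chains / %): 0.333: 39; 1.00: 73; 2.00: 89; 3.00: 99; 4.00: 100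

(standard deviation of a reading: 2 percentage points)

- a reading or a percentage of monomer in chains counts all its forms, free or not
- the concentration of monomer in chains that is asked is that of its free form alone
- "hardly changes" means that all values lie within two and a half points (for a concentration: within two and a half percent of the largest)

1. [monomer in chains] (only what is free in solution) at the end for violet, amber, blue, grey, red, in this order
2. how the row runs (rises all the way / hardly changes / rises, then falls / falls, then rises / falls all the way)

**Two ways.** Take the theta run first: its early reading of 68% at 0.833 min gives a first-order half-life of 0.507 min. The beta run is independent, with the same initiator and a charge 4.15 times as large, and its 73% at 1.00 min reads 0.529 min. The two differ by 0.0220 min, a gap the scatter of 2 percentage points can cover. So I trust the half-life as a reading and treat free monomer as pseudo-first-order, with one half-life at both charges within that scatter.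

**The count.** Taking the longer of the two half-lives, 8.0 min holds 15.1 half-lives: this is the half-life count, the number of half-lives of free monomer that fit into the reading time. By this reckoning 0.00285% of the charge stays free monomer. My row is therefore the charges themselves, but with a warning. A reading adds all forms of monomer in chains together, so the count shows what left free monomer, not how much monomer in chains stays free in solution. Blue, grey and red also stand above the beta charge, where nothing has been read.

**Forecast.** The forecast gave 0.08 M, 0.2 M, 0.4 M, 0.8 M and 1.5 M, a row that rises all the way: “I therefore expect the free chain-bound monomer to equal the charge”.

**Result.** The flasks give 0.0800 M, 0.200 M, 0.400 M, 0.592 M and 0.594 M, a row that rises all the way.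

    initiator → 2 initiating radical (k = 8.10 × 10⁻⁵ s⁻¹)
    free monomer + initiating radical → growing radical + monomer in chains (k = 1.00 × 10⁷ M⁻¹ s⁻¹)
    free monomer + growing radical → monomer in chains + growing radical, rate k3*[growing radical]*[free monomer] (k = 2.80 × 10⁶ M⁻¹ s⁻¹)
    2 growing radical → dead chain (k = 2.00 × 10⁹ M⁻¹ s⁻¹)
    crystals ⇌ monomer in chains, rate k5*(cs5 - [monomer in chains]) while solid is left; crystals form when [monomer in chains] > cs5 (solubility = 0.590 M, k = 0.0140 s⁻¹)

**Count and ceiling.** At 4.00 min the count gives 7.56 half-lives and 0.529% of free monomer left; red shows 0.650% and violet 0.637%. At 8.00 min red's monomer in chains, crystals counted, stands at >99.9%, so the count holds and the free form parts from it. The largest single effect on red's end value is the low solubility of monomer in chains: without it red ends at 1.50 M, with it at 0.594 M, and at the end crystals hold 60.4% of red's charge.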